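## Structural features

Compound 20 is a 9,9′-epoxylignan: one oxolane ring (O1, C2 to C5) whose C3 and C4 each carry an aryl(hydroxy)methyl arm (carbinol carbons Cα and Cα′), the aryl groups being two separate 4-hydroxy-3-methoxyphenyl rings, and the whole molecule is C2-symmetric. Four stereocentres stand in a row, Cα(S)–C3(R)–C4(R)–Cα′(S): the two ring carbons are neighbours and trans, and each is flanked by an exocyclic carbinol centre. The fragile groups are the two para-hydroxybenzylic alcohols, which ionise towards quinone methides under acid, base or heat and are open to hydrogenolysis, and the electron-rich phenols, which periodate or hypervalent iodine would oxidise if they were free. At the ketone oxidation level C3 and C4 become acidic, which is useful (trans is the stable arrangement) and dangerous (epimerisation at both centres of the symmetric diketone, through the meso cis form, would racemise the material). The real difficulty is the absolute configuration of C3 and C4, two ring CH centres with only carbon substituents and no heteroatom to guide a reagent, and after that the relative configuration between each ring carbon and its carbinol. The key step uses the fact that O1–C2–C3 is the skeleton of an opened epoxide and C5–C4–C(=O)Ar that of a 2-aroylacrylate. Only the ring bonds O1–C5 and C3–C4 then have to be made, and the Cα carbonyl on C3 can travel as a 1-arylvinyl group that also serves as the allyl unit for palladium. (In the systematic names of 12 to 14 the ester or ketone carbon takes the lower locant, so this C3 appears there as C4.)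

## Logic of the disconnections

20 ⇒ 18. The two phenolic O–H groups are traced back to O–benzyl bonds. The phenols must be masked through strong base, allylpalladium chemistry and periodate, and the benzyl ether tolerates all of these. Nothing is gained in skeleton. The demand is that the last step cleaves two aryl benzyl ethers without touching the two benzylic C–OH bonds.

18 ⇒ 16. Both carbinol C–H bonds are removed, returning Cα and Cα′ to carbonyl groups. This takes away two of the four stereocentres and leaves a C2-symmetric 1,4-diketone whose ring centres prefer to be trans. The forward step must reduce both ketones (through 17) with the same absolute sense under reagent control, and 16 must not enolise before it is reduced.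

16 ⇒ 14. One carbonyl oxygen is exchanged for a methylene group (C=O from C=CH2). This breaks the symmetry in a useful way: in 14 only one ring carbon is acidic, so the other holds the absolute configuration while the acidic one settles trans to it. The forward step is an oxidative alkene cleavage (through 15) that must be neutral enough not to epimerise the product.

14 ⇒ 12. A carbomethoxy group is added to the ketone α-carbon (the C–H bond is replaced by a C–CO2CH3 bond). The extra carbon is lost later, but it turns that ring carbon into the terminus of a doubly activated acceptor and a stabilised nucleophile. The forward step (through 13) must remove the ester under neutral conditions and deliver the trans ketone.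

12 ⇒ 5 + 9. The ring bonds O1–C5 and C3–C4 are cut. The ring falls into a three-atom O–C–C unit and a two-atom C–C unit, one racemic and one achiral, and every carbon of 20 is present after this one step. This is the largest simplification of the plan: one ring, two bonds and the controlling stereocentre. The demand is that a chiral catalyst turns both enantiomers of 5 into one enantiomer of 12 (through 10 and 11) and that the closure is five-membered.

9 ⇒ 8 ⇒ 6 + 7. The ketone of 9 is returned to a carbinol, and then the bond between the carbinol carbon and the α-carbon of the acrylate is cut. Both pieces are commercial. The forward coupling is slow on an electron-rich aldehyde, and the oxidation must give an acceptor that is used at once.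

5 ⇒ 4 ⇒ 3 ⇒ 2 ⇒ 1. The oxirane is opened back to an aldehyde and a one-carbon ylide (epoxide C–C and C–O bonds), the C=CH2 bond of 4 is cut to an α-methylene condensation of 3, 3 is the oxidation product of 2, and 2 is the O-benzyl ether of 1. The demands are 1,2- and not 1,4-addition of the ylide, and quick handling of the enolisable 3 and the polymerisable 4.

## Other disconnections considered

Alternative 1: The cut runs through both arenes. Each aryl ketone of A1, the bis-phenol corresponding to 16, is traced back to an ynone carbon pair of the bis-ynone A2, and the other four carbons of each benzene ring to the oxygenated diene A3. In the forward step A2 would undergo two [4+2] cycloadditions with A3, and each adduct would lose methanol and its silyl group to aromatise. Reduction of both ketones of A1 would then give 20.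
- In favour: the donor pattern of A3 (1-methoxy, 3-silyloxy) matches the polarity of the ynone, so the phenol should end up para and the methoxy group meta to the acyl group. The step is thermal and needs no catalyst.
- Better than the chosen plan on one point: the phenols appear free, so there is no protecting group and no hydrogenolysis next to labile benzylic alcohols.
- Equal on one point: the carbinols would be set by the same kind of double ketone reduction as in step 10.
- Against it: the hard part of the structure is untouched. An enantiopure trans-3,4-diacyl oxolane is still required in the form of A2 and would need its own asymmetric synthesis or a resolution. A2 is a double Michael acceptor with two acidic ring hydrogens, so its configuration is at risk with any base. A3 has to be prepared. The route spends steps on building two arenes that can be bought with the right substitution.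
- Comparison: the key step sets no stereocentre, whereas step 7 forms the ring, two bonds and the controlling stereocentre in one operation. In step count the alternative is the longer plan.

Alternative 2: The two ring CH2 groups of 20 are traced back to the lactone carbonyls, and the two carbinol C–O bonds to the lactone C–O bonds, of the bis-lactone A5. A5 in turn comes from the chiral cyclobutane diacid A4 by re-forming the bond between its two benzylic carbons. In the forward step PhI(OAc)2 would take two electrons from the bis-phenol A4, the cyclobutane bond between the benzylic carbons would break, and each carboxylic acid would add to the benzylic carbon of the other half, closing two γ-lactones. Hydride reduction of A5 to the tetraol A6 and ether formation between its two primary carbons would give 20.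
- In favour: all four stereocentres derive from one enantiopure precursor. The trans diacid carbons of A4 become C3 and C4, and the exo lactonisations fix the carbinols. No asymmetric reduction and no protecting group is needed.
- Equal or better on symmetry: the plan uses the C2 symmetry from the first step.
- Better on step count: it is potentially the shortest of all the plans.
- Against it: A4 must be the head-to-head, trans-diacid dimer in enantiopure form. The fragmentation has to outrun ordinary phenol oxidation (ortho-quinone formation, acetoxylation, coupling). The endgame is the weakest part: A6 has four hydroxyl groups and two free phenols, and its para-hydroxybenzylic carbinols ionise far more readily than the primary alcohols, so ring closure would tend towards the 2,6-diaryl-3,7-dioxabicyclo[3.3.0]octane skeleton and not the 3,4-disubstituted oxolane of 20.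
- Comparison: the chosen plan closes the oxolane while both benzylic oxygens are still at the ketone or alkene level, so this wrong-ring closure cannot occur. The alternative's stereochemical relay is stereospecific and needs no chiral catalyst, but it relies on a stoichiometric oxidation that is mechanistically less secure than the annulation of step 7.

Alternative 3: The ring bonds C3–C2 and C4–C5 are cut so that both ring CH2 carbons return to carbon monoxide, leaving the E-alkene A7, a C2-symmetric bis-silyl ether of an enediol. In the forward step divalent palladium (PdCl2) with CuCl2 as reoxidant, CO and methanol would add two methoxycarbonyl groups syn across the alkene to give the succinate A8. No ring closes. Ester reduction, ether closure between the two new primary carbons, desilylation and debenzylation would lead to 20.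
- In favour: both carbinol centres are in place before any C–C bond is made and can come from a well-tested asymmetric reduction of a symmetrical precursor. They then direct the ring carbons, and the C1 source is cheap.
- Better than the chosen plan on one point: an epimerisable diketone never exists.
- Equal on two points: the ether closure is unambiguous because the benzylic oxygens are silylated, and the step count is about the same (roughly five steps to A7, the key step, and four after it).
- Against it: internal alkenes flanked by two branched allylic centres are poor substrates for double alkoxycarbonylation. β-Hydride elimination to unsaturated monoesters is a likely competitor, as is ionisation of the electron-rich allylic and benzylic silyl ethers by divalent palladium or by the HCl released from CuCl2. The two faces of the alkene in A7 are diastereotopic (the C2 axis is perpendicular to the alkene plane), so face selectivity would rest on allylic 1,3-strain alone. Pressurised CO is a handling burden.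
- Comparison: the chosen plan sets the ring carbons with a catalyst in a reaction class with direct precedent. The alternative relies on substrate control in a step without close precedent on such hindered alkenes.

Key step: step 7

Remarks before the steps:
- Structure check: the configuration of 12 is (3S,4R). The carbon bearing the arylvinyl group (4R) is the one that becomes an R ring carbon of 20; its descriptor reads S in 14 only because the substituent priorities change. No correction of connectivity or configuration is needed. The configuration at the quaternary carbon of 12 does not affect the outcome, because that centre is erased in step 8.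
- Assumption: the (R,R) antipode of the diphosphine is written in step 7 on the assumption that it leads to the 4R centre of 12. If the sense of induction is the opposite, the (S,S) antipode is used and nothing else changes.
- Compounds 6 and 7 are taken as commercial. The acceptor 9 is reached in two steps by a carbinol-oxidation route, which avoids condensing a β-keto ester with formaldehyde.

## Steps

Step 1
Reactants: 1 homovanillyl alcohol
Product: 2 2-(4-benzyloxy-3-methoxyphenyl)ethanol
Conditions: BnBr (1.1 equiv), K2CO3, acetone, reflux
Reagents that add atoms: benzyl bromide, BrCc1ccccc1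
Why: Williamson ether synthesis; K2CO3 deprotonates only the phenol, which is far more acidic than the primary alcohol, so O-benzylation is selective, and the benzyl ether is inert to every later step before the last.

Step 2
Reactants: 2 2-(4-benzyloxy-3-methoxyphenyl)ethanol
Product: 3 (4-benzyloxy-3-methoxyphenyl)acetaldehyde
Conditions: DMP (1.2 equiv), CH2Cl2, 0 °C to rt
Reagents that add atoms: none
Why: Dess–Martin oxidation stops at the aldehyde under neutral, non-aqueous conditions, which suits an enolisable arylacetaldehyde; the crude aldehyde is carried on without storage.

Step 3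
Reactants: 3 (4-benzyloxy-3-methoxyphenyl)acetaldehyde
Product: 4 2-(4-benzyloxy-3-methoxyphenyl)prop-2-enal
Conditions: aq. HCHO (37 %), pyrrolidine (10 mol %), EtCO2H (10 mol %), i-PrOH, 45 °C
Reagents that add atoms: formaldehyde, C=O
Why: Amine-catalysed Mannich condensation followed by elimination (α-methylenation of an aldehyde): the enamine of 3 adds to the iminium ion of formaldehyde and the β-amino aldehyde expels the catalyst; once the alkene has formed no α-hydrogen is left, so the reaction stops at the mono-methylene stage.

Step 4
Reactants: 4 2-(4-benzyloxy-3-methoxyphenyl)prop-2-enal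
Product: 5 racemic 2-[1-(4-benzyloxy-3-methoxyphenyl)ethenyl]oxirane
Conditions: Me3S+ I− (1.3 equiv), KOt-Bu (1.3 equiv), DMSO–THF, 0 °C to rt
Reagents that add atoms: trimethylsulfonium iodide, C[S+](C)C.[I-]
Why: Corey–Chaykovsky epoxidation: the unstabilised sulfonium ylide adds 1,2 to the aldehyde of the enal and the betaine closes to the oxirane with loss of dimethyl sulfide, whereas conjugate addition is the domain of sulfoxonium ylides; 4 has no α-hydrogen, so enolisation cannot compete, and the racemic epoxide is what the key step requires.

Step 5
Reactants: 6 4-benzyloxy-3-methoxybenzaldehyde; 7 methyl acrylate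
Product: 8 racemic methyl 2-[(4-benzyloxy-3-methoxyphenyl)(hydroxy)methyl]prop-2-enoate
Conditions: DABCO (1 equiv), acrylate in excess, MeOH (small volume), rt, several days
Reagents that add atoms: none
Why: Morita–Baylis–Hillman reaction: DABCO adds to the acrylate, the ammonium enolate adds to the aldehyde, and proton transfer with elimination returns the amine, so the two reactants combine without loss of any atom; electron-rich benzaldehydes react slowly, which is accepted here, and the new carbinol centre is racemic and is destroyed in step 6.

Step 6
Reactants: 8 racemic methyl 2-[(4-benzyloxy-3-methoxyphenyl)(hydroxy)methyl]prop-2-enoate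
Product: 9 methyl 2-(4-benzyloxy-3-methoxybenzoyl)prop-2-enoate
Conditions: DMP (1.2 equiv), CH2Cl2, 0 °C to rt; short silica plug, used the same day
Reagents that add atoms: none
Why: Dess–Martin oxidation of the secondary allylic, benzylic alcohol gives the 2-aroylacrylate without acid or base, so nothing can add to the very electrophilic product; acceptors of this kind dimerise on standing, which is why 9 is not stored.

Step 7
Reactants: 5 racemic 2-[1-(4-benzyloxy-3-methoxyphenyl)ethenyl]oxirane; 9 methyl 2-(4-benzyloxy-3-methoxybenzoyl)prop-2-enoate
Product: 12 methyl (3S,4R)-3-(4-benzyloxy-3-methoxybenzoyl)-4-[1-(4-benzyloxy-3-methoxyphenyl)ethenyl]oxolane-3-carboxylate, via allylpalladium alkoxide zwitterion 10 (not isolated), via ring-open palladium enolate 11 (not isolated)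
Conditions: Pd2(dba)3·CHCl3 (2.5 mol %), (1R,2R)-N,N′-bis[2-(diphenylphosphino)benzoyl]cyclohexane-1,2-diamine (7.5 mol %), degassed CH2Cl2, 0 °C to rt, slow addition of the acrylate to the epoxide (1.3 equiv)
Reagents that add atoms: none
Why: The zerovalent palladium–diphosphine complex opens the allylic C–O bond of either enantiomer of 5 with inversion and gives the 2-aryl π-allylpalladium alkoxide 10; its two diastereomeric forms exchange through the η1 complex at the unsubstituted CH2 terminus faster than they are consumed, so the racemate should drain through one channel (dynamic kinetic asymmetric transformation). The alkoxide adds reversibly to the unsubstituted β-carbon of 9 (ring bond O–CH2) and gives the stabilised β-keto ester enolate 11. Enolate 11 then attacks the substituted allyl terminus anti to palladium (ring C–C bond), which closes the oxolane in a 5-exo mode and releases the catalyst; attack at the CH2 terminus would need a seven-membered ring and is not expected to compete. The closest known reaction type is the palladium-catalysed zwitterionic [3+2] annulation of vinyl epoxides or vinylethylene carbonates with doubly activated alkenes, which has enantioselective variants with chiral phosphines, together with the deracemising allylic substitutions of vinyl epoxides with this ligand class. The ring carbon that carries the arylvinyl group (4R in 12) is set by the chiral ligand in the ring-closing step, because the ligand pocket decides which face of the equilibrating allyl unit the tethered enolate reaches. The quaternary carbon (3S in 12) is set relative to it by the expected preference of the larger aroyl group to lie trans to the arylvinyl group, and either outcome is acceptable because this centre is erased in step 8. The step needs oxa-Michael addition in preference to attack of the alkoxide on the ketone, and five-ring closure: the doubly activated, unhindered CH2 of 9 secures the first and the two-atom tether between enolate carbon and allyl terminus the second. Slow addition of 9 to a small excess of 5 keeps the acceptor concentration low and limits its self-condensation.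

Step 8
Reactants: 12 methyl (3S,4R)-3-(4-benzyloxy-3-methoxybenzoyl)-4-[1-(4-benzyloxy-3-methoxyphenyl)ethenyl]oxolane-3-carboxylate
Product: 14 (4-benzyloxy-3-methoxyphenyl){(3R,4S)-4-[1-(4-benzyloxy-3-methoxyphenyl)ethenyl]oxolan-3-yl}methanone, via lithium keto carboxylate 13 (not isolated)
Conditions: LiCl (3 equiv), H2O (3 equiv), DMSO, 120–130 °C
Reagents that add atoms: none
Why: Krapcho dealkoxycarbonylation: chloride attacks the ester methyl group in an SN2 reaction, the β-keto carboxylate 13 loses CO2 and water protonates the enolate; the ketone α-carbon equilibrates through its enol to the trans isomer, while the arylvinyl-bearing carbon has no acidic hydrogen and keeps its configuration. The temperature is kept at the lowest effective value so that chloride does not attack the benzyl ether para to the ketone.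

Step 9
Reactants: 14 (4-benzyloxy-3-methoxyphenyl){(3R,4S)-4-[1-(4-benzyloxy-3-methoxyphenyl)ethenyl]oxolan-3-yl}methanone
Product: 16 (3R,4R)-oxolane-3,4-diylbis[(4-benzyloxy-3-methoxyphenyl)methanone], via vicinal diol 15 (not isolated)
Conditions: OsO4 (2 mol %), NaIO4 (4 equiv), 2,6-lutidine (2 equiv), 1,4-dioxane–H2O (3:1), rt
Reagents that add atoms: osmium tetroxide, O=[Os](=O)(=O)=O; sodium periodate, [Na+].[O-]I(=O)(=O)=O
Why: Lemieux–Johnson oxidation: catalytic OsO4 dihydroxylates the electron-rich 1,1-disubstituted alkene to diol 15, which periodate cleaves to the aryl ketone and formaldehyde while it reoxidises osmium; 2,6-lutidine buffers the mixture and is too weak a base to enolise the product, so the trans configuration should be retained.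

Step 10
Reactants: 16 (3R,4R)-oxolane-3,4-diylbis[(4-benzyloxy-3-methoxyphenyl)methanone]
Product: 18 (S,S)-[(3R,4R)-oxolane-3,4-diyl]bis[(4-benzyloxy-3-methoxyphenyl)methanol], via mono-reduced hydroxy ketone 17 (not isolated)
Conditions: (R)-2-methyl-CBS-oxazaborolidine (C18H20BNO, 0.3 equiv), BH3·SMe2 (2.4 equiv), THF, −20 °C; then MeOH
Reagents that add atoms: none
Why: Corey–Bakshi–Shibata reduction: each aryl ketone binds to the ring boron of the catalyst with the aryl group as the large substituent and receives hydride from the borane held on nitrogen, which with the R catalyst gives the S carbinol; both carbonyls are reduced under catalyst control, the first giving 17. The Felkin–Anh preference of the adjacent ring stereocentre (the more substituted ring carbon as the large group) is expected to point the same way.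

Step 11
Reactants: 18 (S,S)-[(3R,4R)-oxolane-3,4-diyl]bis[(4-benzyloxy-3-methoxyphenyl)methanol]
Product: 20 (S,S)-[(3R,4R)-oxolane-3,4-diyl]bis[(4-hydroxy-3-methoxyphenyl)methanol], via mono-benzyl ether 19 (not isolated)
Conditions: H2 (1 atm), 10 % Pd/C, EtOAc–EtOH, rt, stopped after 2 equiv H2
Reagents that add atoms: none
Why: Catalytic hydrogenolysis: aryl benzyl ethers are cleaved over Pd/C under neutral conditions much faster than secondary benzylic alcohols, so both phenols should be freed (through 19) with the four stereocentres untouched.

## Compound list

1 | homovanillyl alcohol [2-(4-hydroxy-3-methoxyphenyl)ethanol] | COc1cc(CCO)ccc1O | starting material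
2 | 2-(4-benzyloxy-3-methoxyphenyl)ethanol | COc1cc(CCO)ccc1OCc1ccccc1 | intermediate
3 | (4-benzyloxy-3-methoxyphenyl)acetaldehyde | COc1cc(CC=O)ccc1OCc1ccccc1 | intermediate
4 | 2-(4-benzyloxy-3-methoxyphenyl)prop-2-enal | C=C(C=O)c1ccc(OCc2ccccc2)c(OC)c1 | intermediate
5 | racemic 2-[1-(4-benzyloxy-3-methoxyphenyl)ethenyl]oxirane | C=C(C1CO1)c1ccc(OCc2ccccc2)c(OC)c1 | intermediate
6 | 4-benzyloxy-3-methoxybenzaldehyde | O=Cc1ccc(OCc2ccccc2)c(OC)c1 | starting material
7 | methyl acrylate | C=CC(=O)OC | starting material
8 | racemic methyl 2-[(4-benzyloxy-3-methoxyphenyl)(hydroxy)methyl]prop-2-enoate | C=C(C(=O)OC)C(O)c1ccc(OCc2ccccc2)c(OC)c1 | intermediate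
9 | methyl 2-(4-benzyloxy-3-methoxybenzoyl)prop-2-enoate | C=C(C(=O)OC)C(=O)c1ccc(OCc2ccccc2)c(OC)c1 | intermediate
10 | 2-aryl allylpalladium alkoxide zwitterion from 5 (not isolated; drawn as its η1 form, diphosphine left out) | [O-]CC=C(C[Pd+])c1ccc(OCc2ccccc2)c(OC)c1 | intermediate
11 | ring-open oxa-Michael adduct, β-keto ester enolate carrying the allylpalladium unit (not isolated; drawn as its η1 form, diphosphine left out) | COC(=O)C(COCC=C(C[Pd+])c1ccc(OCc2ccccc2)c(OC)c1)=C([O-])c1ccc(OCc2ccccc2)c(OC)c1 | intermediate
12 | methyl (3S,4R)-3-(4-benzyloxy-3-methoxybenzoyl)-4-[1-(4-benzyloxy-3-methoxyphenyl)ethenyl]oxolane-3-carboxylate | C=C(c1ccc(OCc2ccccc2)c(OC)c1)[C@H]1COC[C@]1(C(=O)OC)C(=O)c1ccc(OCc2ccccc2)c(OC)c1 | intermediate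
13 | lithium (3S,4R)-3-(4-benzyloxy-3-methoxybenzoyl)-4-[1-(4-benzyloxy-3-methoxyphenyl)ethenyl]oxolane-3-carboxylate (not isolated) | C=C(c1ccc(OCc2ccccc2)c(OC)c1)[C@H]1COC[C@]1(C(=O)[O-])C(=O)c1ccc(OCc2ccccc2)c(OC)c1.[Li+] | intermediate
14 | (4-benzyloxy-3-methoxyphenyl){(3R,4S)-4-[1-(4-benzyloxy-3-methoxyphenyl)ethenyl]oxolan-3-yl}methanone (trans) | C=C(c1ccc(OCc2ccccc2)c(OC)c1)[C@H]1COC[C@@H]1C(=O)c1ccc(OCc2ccccc2)c(OC)c1 | intermediate
15 | (4-benzyloxy-3-methoxyphenyl){(3R,4R)-4-[1-(4-benzyloxy-3-methoxyphenyl)-1,2-dihydroxyethyl]oxolan-3-yl}methanone, both epimers at the tertiary carbinol (not isolated) | OCC(O)(c1ccc(OCc2ccccc2)c(OC)c1)[C@H]1COC[C@@H]1C(=O)c1ccc(OCc2ccccc2)c(OC)c1 | intermediate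
16 | (3R,4R)-oxolane-3,4-diylbis[(4-benzyloxy-3-methoxyphenyl)methanone] | O=C(c1ccc(OCc2ccccc2)c(OC)c1)[C@H]1COC[C@@H]1C(=O)c1ccc(OCc2ccccc2)c(OC)c1 | intermediate
17 | (4-benzyloxy-3-methoxyphenyl){(3R,4R)-4-[(S)-(4-benzyloxy-3-methoxyphenyl)(hydroxy)methyl]oxolan-3-yl}methanone (not isolated) | O=C(c1ccc(OCc2ccccc2)c(OC)c1)[C@H]1COC[C@@H]1[C@H](O)c1ccc(OCc2ccccc2)c(OC)c1 | intermediate
18 | (S,S)-[(3R,4R)-oxolane-3,4-diyl]bis[(4-benzyloxy-3-methoxyphenyl)methanol] | COc1cc([C@@H](O)[C@H]2COC[C@@H]2[C@H](O)c2ccc(OCc3ccccc3)c(OC)c2)ccc1OCc1ccccc1 | intermediate
19 | (S)-(4-benzyloxy-3-methoxyphenyl){(3R,4R)-4-[(S)-hydroxy(4-hydroxy-3-methoxyphenyl)methyl]oxolan-3-yl}methanol (not isolated) | COc1cc([C@@H](O)[C@H]2COC[C@@H]2[C@H](O)c2ccc(OCc3ccccc3)c(OC)c2)ccc1O | intermediate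
20 | (S,S)-[(3R,4R)-oxolane-3,4-diyl]bis[(4-hydroxy-3-methoxyphenyl)methanol] | COc1cc([C@@H](O)[C@H]2COC[C@@H]2[C@H](O)c2ccc(O)c(OC)c2)ccc1O | target

## Step count and least certain steps

Total step count: 11. Longest linear sequence: 9 steps (steps 1, 2, 3, 4, 7, 8, 9, 10, 11); the acceptor branch (steps 5 and 6) joins at step 7.

Step 7 (key step). The most likely failure is insufficient enantiodifferentiation. Ring closure of the tethered enolate may be faster than the π–σ–π exchange of the two allyl complexes, or the aryl group on the central allyl carbon may fit the ligand pocket poorly. Isomerisation of the epoxide by β-hydride elimination and self-condensation of the acceptor would lower the conversion.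
- Fallback: it sets out from 5 and 9 and comes back at 18. The annulation is run without a chiral ligand, with Pd(PPh3)4 as the zerovalent palladium source. This gives 12 as a racemate, that is, together with its enantiomer methyl (3R,4S)-3-(4-benzyloxy-3-methoxybenzoyl)-4-[1-(4-benzyloxy-3-methoxyphenyl)ethenyl]oxolane-3-carboxylate F1.
- Steps 8 and 9 applied to this mixture give 14 and 16 accompanied by the enantiomeric ketone (4-benzyloxy-3-methoxyphenyl){(3S,4R)-4-[1-(4-benzyloxy-3-methoxyphenyl)ethenyl]oxolan-3-yl}methanone F2 and the enantiomeric diketone (3S,4S)-oxolane-3,4-diylbis[(4-benzyloxy-3-methoxyphenyl)methanone] F3.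
- The reduction of step 10, which is under reagent control, then turns 16 into 18 and F3 into the diastereomeric diol (S,S)-[(3S,4S)-oxolane-3,4-diyl]bis[(4-benzyloxy-3-methoxyphenyl)methanol] F4. 18 and F4 are diastereomers and would be separated by chromatography or crystallisation. The absolute configuration then rests on the oxazaborolidine alone, at the cost of half the material.

Step 10. The most likely failure is loss of configurational purity in two ways: enolisation of the symmetric diketone towards the meso cis form before it is reduced, and incomplete catalyst control at one of the two carbonyls, because an aryl ketone with a branched α-carbon offers a smaller size difference to the catalyst.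
- Fallback: it sets out from 14 and comes back at 18. The single ketone of 14 is reduced with the same oxazaborolidine and borane to (S)-(4-benzyloxy-3-methoxyphenyl){(3R,4S)-4-[1-(4-benzyloxy-3-methoxyphenyl)ethenyl]oxolan-3-yl}methanol F5, whose diastereomeric purity can be checked and improved by chromatography.
- Lemieux–Johnson cleavage of F5 (OsO4 catalyst, NaIO4) passes through 1-(4-benzyloxy-3-methoxyphenyl)-1-{(3R,4R)-4-[(S)-(4-benzyloxy-3-methoxyphenyl)(hydroxy)methyl]oxolan-3-yl}ethane-1,2-diol F6 (not isolated) and gives 17, now isolated. A second oxazaborolidine reduction gives 18.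
- A symmetric diketone never forms in this sequence, and each carbinol is set separately, for one more step.

Step 5. The most likely failure is stalled conversion, because the electron-rich aldehyde is a poor electrophile for the ammonium enolate, together with slow polymerisation of the acrylate over the long reaction time.
- Fallback: it sets out from 6 and comes back at 8. Methyl propiolate is hydroaluminated with i-Bu2AlH in the presence of N-methylmorpholine N-oxide in THF to give methyl 2-(diisobutylalumanyl)prop-2-enoate F7. This preformed α-metalated acrylate adds to 6 at 0 °C and gives 8 after aqueous work-up. The amine-catalysed equilibrium is replaced by an irreversible addition of a stoichiometric vinylmetal reagent.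

Step 11. The most likely failure is over-reduction, that is, hydrogenolysis of the benzylic C–OH bonds, which the para oxygen assists once a phenol has been freed.
- Fallback: it sets out from 16 and comes back at 20. The hydrogenolysis is moved ahead of the reduction, where no benzylic C–O bond exists yet. H2 over 10 % Pd/C in EtOAc converts 16 into (3R,4R)-oxolane-3,4-diylbis[(4-hydroxy-3-methoxyphenyl)methanone] F8 (the same substance as A1).
- N,O-Bis(trimethylsilyl)acetamide masks the phenols under neutral conditions as (3R,4R)-oxolane-3,4-diylbis{[3-methoxy-4-(trimethylsilyloxy)phenyl]methanone} F9.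
- Reduction as in step 10 gives (S,S)-[(3R,4R)-oxolane-3,4-diyl]bis{[3-methoxy-4-(trimethylsilyloxy)phenyl]methanol} F10, and brief treatment with K2CO3 in methanol removes the aryl silyl ethers to give 20. The final deprotection is then a mild solvolysis and not a reduction.

## Further compounds

F1 | step 7 | methyl (3R,4S)-3-(4-benzyloxy-3-methoxybenzoyl)-4-[1-(4-benzyloxy-3-methoxyphenyl)ethenyl]oxolane-3-carboxylate | C=C(c1ccc(OCc2ccccc2)c(OC)c1)[C@@H]1COC[C@@]1(C(=O)OC)C(=O)c1ccc(OCc2ccccc2)c(OC)c1
F2 | step 7 | (4-benzyloxy-3-methoxyphenyl){(3S,4R)-4-[1-(4-benzyloxy-3-methoxyphenyl)ethenyl]oxolan-3-yl}methanone | C=C(c1ccc(OCc2ccccc2)c(OC)c1)[C@@H]1COC[C@H]1C(=O)c1ccc(OCc2ccccc2)c(OC)c1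
F3 | step 7 | (3S,4S)-oxolane-3,4-diylbis[(4-benzyloxy-3-methoxyphenyl)methanone] | O=C(c1ccc(OCc2ccccc2)c(OC)c1)[C@@H]1COC[C@H]1C(=O)c1ccc(OCc2ccccc2)c(OC)c1
F4 | step 7 | (S,S)-[(3S,4S)-oxolane-3,4-diyl]bis[(4-benzyloxy-3-methoxyphenyl)methanol] | COc1cc([C@@H](O)[C@@H]2COC[C@H]2[C@H](O)c2ccc(OCc3ccccc3)c(OC)c2)ccc1OCc1ccccc1
F5 | step 10 | (S)-(4-benzyloxy-3-methoxyphenyl){(3R,4S)-4-[1-(4-benzyloxy-3-methoxyphenyl)ethenyl]oxolan-3-yl}methanol | C=C(c1ccc(OCc2ccccc2)c(OC)c1)[C@H]1COC[C@@H]1[C@H](O)c1ccc(OCc2ccccc2)c(OC)c1
F6 | step 10 | 1-(4-benzyloxy-3-methoxyphenyl)-1-{(3R,4R)-4-[(S)-(4-benzyloxy-3-methoxyphenyl)(hydroxy)methyl]oxolan-3-yl}ethane-1,2-diol, both epimers at the tertiary carbinol | OCC(O)(c1ccc(OCc2ccccc2)c(OC)c1)[C@H]1COC[C@@H]1[C@H](O)c1ccc(OCc2ccccc2)c(OC)c1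
F7 | step 5 | methyl 2-(diisobutylalumanyl)prop-2-enoate | C=C(C(=O)OC)[Al](CC(C)C)CC(C)C
F8 | step 11 | (3R,4R)-oxolane-3,4-diylbis[(4-hydroxy-3-methoxyphenyl)methanone] | COc1cc(C(=O)[C@H]2COC[C@@H]2C(=O)c2ccc(O)c(OC)c2)ccc1O
F9 | step 11 | (3R,4R)-oxolane-3,4-diylbis{[3-methoxy-4-(trimethylsilyloxy)phenyl]methanone} | COc1cc(C(=O)[C@H]2COC[C@@H]2C(=O)c2ccc(O[Si](C)(C)C)c(OC)c2)ccc1O[Si](C)(C)C
F10 | step 11 | (S,S)-[(3R,4R)-oxolane-3,4-diyl]bis{[3-methoxy-4-(trimethylsilyloxy)phenyl]methanol} | COc1cc([C@@H](O)[C@H]2COC[C@@H]2[C@H](O)c2ccc(O[Si](C)(C)C)c(OC)c2)ccc1O[Si](C)(C)C
A1 | alternative 1 | (3R,4R)-3,4-bis(4-hydroxy-3-methoxybenzoyl)tetrahydrofuran | COc1cc(C(=O)[C@H]2COC[C@@H]2C(=O)c2ccc(O)c(OC)c2)ccc1O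
A2 | alternative 1 | 1,1′-[(3R,4R)-oxolane-3,4-diyl]bis(prop-2-yn-1-one) | C#CC(=O)[C@H]1COC[C@@H]1C(=O)C#C
A3 | alternative 1 | 1,2-dimethoxy-3-(trimethylsilyloxy)buta-1,3-diene | COC=C(OC)C(=C)O[Si](C)(C)C
A4 | alternative 2 | (1R,2R,3S,4S)-3,4-bis(4-hydroxy-3-methoxyphenyl)cyclobutane-1,2-dicarboxylic acid (all-trans) | OC(=O)[C@H]1[C@H](C(=O)O)[C@@H](c2ccc(O)c(OC)c2)[C@@H]1c1ccc(O)c(OC)c1
A5 | alternative 2 | exo,exo-2,6-bis(4-hydroxy-3-methoxyphenyl)-3,7-dioxabicyclo[3.3.0]octane-4,8-dione (enantiomer that maps onto 20) | COc1cc([C@H]2OC(=O)[C@H]3[C@@H]2C(=O)O[C@@H]3c2ccc(O)c(OC)c2)ccc1O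
A6 | alternative 2 | (1S,2R,3R,4S)-1,4-bis(4-hydroxy-3-methoxyphenyl)-2,3-bis(hydroxymethyl)butane-1,4-diol | COc1cc([C@@H](O)[C@@H](CO)[C@H](CO)[C@H](O)c2ccc(O)c(OC)c2)ccc1O
A7 | alternative 3 | (1S,4S,2E)-1,4-bis(4-benzyloxy-3-methoxyphenyl)-1,4-bis(tert-butyldimethylsilyloxy)but-2-ene | COc1cc([C@@H](O[Si](C)(C)C(C)(C)C)/C=C/[C@H](O[Si](C)(C)C(C)(C)C)c2ccc(OCc3ccccc3)c(OC)c2)ccc1OCc1ccccc1
A8 | alternative 3 | dimethyl (2S,3S)-2,3-bis[(S)-(4-benzyloxy-3-methoxyphenyl)(tert-butyldimethylsilyloxy)methyl]succinate | COc1cc([C@@H](O[Si](C)(C)C(C)(C)C)[C@@H](C(=O)OC)[C@H](C(=O)OC)[C@H](O[Si](C)(C)C(C)(C)C)c2ccc(OCc3ccccc3)c(OC)c2)ccc1OCc1ccccc1
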